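The C2-symmetric target is cut in ring A of each half (C4a–C5–C6–C7–C8–C8a) at C7–C8 and C5–C6. This exposes C6–C7(CH3)(O) as a lactic acid unit. It exposes C5–C4a–C8a–C8 as a 4-methylnicotinoyl unit of ring B. In the key step the enolate of the (R)-lactic acid pivalaldehyde acetal is C-acylated by the nicotinoyl chloride. The picolylic C5 anion then closes onto the lactone carbonyl. Both bonds, ring A, both carbonyls and quaternary C7 arise in one flask, with loss of pivalaldehyde. The precursors are a dienyl-substituted pyridine acid and a dioxolanone. Double N-alkylation with a C4 linker and C5 chlorination finish the synthesis.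

Key step: step 5

Remark: azaphilone numbering is used for each half (C1, N2, C3, C4, C4a, C5 to C8, C8a; ring A is the carbocycle, ring B the nitrogen ring). The descriptor at C7 reads R in 16, 17, 20 and 21 and S in 22 only because enolisation at C6 or the missing chlorine at C5 changes the priority order of C6 and C8; the spatial arrangement is the same throughout.

Step 1
Reactants: 1 (S)-2-methylbutan-1-ol; 2 2-(triphenylphosphoranylidene)propanal
Product: 4 (2E,4S)-2,4-dimethylhex-2-enal, via (S)-2-methylbutanal 3 (not isolated)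
Conditions: TEMPO (2,2,6,6-tetramethylpiperidin-1-oxyl, 10 mol %), PhI(OAc)2 (1.1 equiv), ClCH2CH2Cl, rt; then 2, 80 °C
Reagents that add atoms: none
Why: The oxoammonium-catalysed oxidation stops at the aldehyde and the Wittig reaction of the stabilised ylide should give the E-trisubstituted enal; the stereocentre (later C13) comes from the chiral pool, and telescoping spares the volatile, epimerisable aldehyde any handling.

Step 2
Reactants: 4 (2E,4S)-2,4-dimethylhex-2-enal; 5 bis(pinacolatoboryl)methane
Product: 7 2-[(1E,3E,5S)-3,5-dimethylhepta-1,3-dien-1-yl]-4,4,5,5-tetramethyl-1,3,2-dioxaborolane, via lithium bis(pinacolatoboryl)methanide 6 (not isolated)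
Conditions: 5, lithium 2,2,6,6-tetramethylpiperidide, THF, 0 °C; then 4, −78 °C → rt
Reagents that add atoms: none
Why: In this boron-Wittig olefination the gem-diboryl carbanion adds 1,2 to the hindered enal, and syn B–O elimination should give the E-alkenyl boronate without touching the existing alkene or stereocentre.

Step 3
Reactants: 7 dienyl pinacol boronate; 8 6-chloro-4-methylpyridine-3-carboxylic acid
Product: 9 6-[(1E,3E,5S)-3,5-dimethylhepta-1,3-dien-1-yl]-4-methylpyridine-3-carboxylic acid
Conditions: Pd(dppf)Cl2 (3 mol %), K2CO3 (3.5 equiv), 1,4-dioxane/H2O, 85 °C; then aq. HCl to pH 4–5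
Reagents that add atoms: none
Why: This is a Suzuki–Miyaura coupling; the C–Cl bond next to the pyridine nitrogen and para to the carboxylate is activated for oxidative addition, and the coupling keeps both alkene geometries.

Step 4
Reactants: 10 (R)-lactic acid; 11 pivalaldehyde
Product: 12 (2R,5R)-2-tert-butyl-5-methyl-1,3-dioxolan-4-one (cis)
Conditions: p-toluenesulfonic acid (cat.), pentane, reflux, azeotropic removal of water; crystallisation from pentane/Et2O, −78 °C
Reagents that add atoms: none
Why: Acid-catalysed acetalisation under thermodynamic control favours the cis isomer, so the lactate carbon sets the new acetal stereocentre C2, and low-temperature crystallisation removes the trans isomer.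

Step 5
Reactants: 9 dienyl-substituted 4-methylnicotinic acid; 12 (2R,5R)-2-tert-butyl-5-methyl-1,3-dioxolan-4-one
Product: 17 (7R)-3-[(1E,3E,5S)-3,5-dimethylhepta-1,3-dien-1-yl]-7-methyl-8-oxo-7,8-dihydroisoquinoline-6,7-diyl diacetate, via acid chloride 13 (not isolated), via lithium enolate 14 (not isolated), via C-acylated dioxolanone 15 (not isolated), via ring-closed lithium enolate 16 (not isolated)
Conditions: (a) 9, 1-chloro-N,N,2-trimethylprop-1-en-1-amine (1.05 equiv), THF, 0 °C → rt; (b) 12, LiN(iPr)2 (1.05 equiv), THF, −78 °C, then the solution of 13, −78 °C; (c) LiN(SiMe3)2 (1.1 equiv), −78 → 0 °C; (d) Ac2O (4 equiv), Et3N, 4-(dimethylamino)pyridine (cat.), 0 °C → rt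
Reagents that add atoms: acetic anhydride CC(=O)OC(C)=O
Why: Proposed new method: enolate 14 is C-acylated by aroyl chloride 13 on the face anti to the tert-butyl group (C7–C8 bond), LiN(SiMe3)2 then deprotonates the 4-methyl group, which is now both gamma-picolylic and ortho to the new ketone, and the resulting aza-dienolate attacks the dioxolanone carbonyl (C5–C6 bond), whose collapse expels the acetal oxygen, sheds pivalaldehyde and bares the C7 oxygen for acetylation in the same flask. The closest known reaction types are the acylation of alpha,alpha-disubstituted lithium ester enolates by acid chlorides, the alkylations and aldol additions of this dioxolanone enolate under self-regeneration of stereocentres, and the toluate-anion annulations that end in a Dieckmann-type acyl transfer; their union, in which the dioxolanone acts as donor at C7 and acceptor at C6, has not been shown. Ring A closes in a 6-exo-trig mode. The only new stereocentre, quaternary C7, is controlled by the acetal carbon of 12, so the aroyl group takes the place of the lactate hydrogen with retention, and C7 cannot epimerise afterwards because it bears no hydrogen. The step needs C- over O-acylation and acylation faster than proton transfer from the 4-methyl group, which the acid chloride at −78 °C and the lithium counter-ion should secure, and it needs deprotonation at the 4-methyl group rather than along the dienyl chain, which the ortho ketone and the mild amide base should secure. Excess Ac2O caps O6 as the enol acetate, which fixes ring B as a pyridine whose nitrogen is the only nucleophilic site left for step 6.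

Step 6
Reactants: 17 diacetate (two equivalents); 18 1,4-diiodobutane
Product: 21 2,2'-(butane-1,4-diyl)bis{(7R)-7-acetoxy-3-[(1E,3E,5S)-3,5-dimethylhepta-1,3-dien-1-yl]-7-methylisoquinoline-6,8(2H,7H)-dione}, via butane-1,4-diyl bis(triflate) 19 (not isolated), via bis(isoquinolinium) bis(triflate) 20 (not isolated)
Conditions: 18, AgOSO2CF3 (2.0 equiv), CH2Cl2, 0 °C → rt, AgI filtered off; then 17 (2.05 equiv), 2,6-di-tert-butylpyridine (0.2 equiv), CH2Cl2, rt → 35 °C; then sat. aq. NaHCO3, THF, rt
Reagents that add atoms: none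
Why: In this Menshutkin reaction, with O6 masked, the pyridine nitrogen is the only nucleophile for the primary bis(triflate); the 6-acetoxy group on the resulting cationic ring is an activated ester that bicarbonate cleaves to the neutral vinylogous pyridone, while the tertiary C7 acetate and all stereocentres stay untouched.

Step 7
Reactants: 21 bridged bis(vinylogous pyridone)
Product: 22 penazaphilone I, the (7S,7'S,13S,13'S) target
Conditions: N-chlorosuccinimide (2.1 equiv), CH2Cl2, 0 °C → rt, dark
Reagents that add atoms: N-chlorosuccinimide O=C1CCC(=O)N1Cl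
Why: This is the electrophilic chlorination of a vinylogous amide; C5 is the alpha carbon of the push-pull system N2–C3=C4–C4a=C5–C6=O and the site halogenated in azaphilone chemistry, so both C5 positions should react before the dienyl chains, and no stereocentre is affected.

Compound list
1 | (S)-2-methylbutan-1-ol | CC[C@H](C)CO | starting material
2 | 2-(triphenylphosphoranylidene)propanal | CC(C=O)=P(c1ccccc1)(c1ccccc1)c1ccccc1 | starting material
3 | (S)-2-methylbutanal | CC[C@H](C)C=O | intermediate
4 | (2E,4S)-2,4-dimethylhex-2-enal | CC[C@H](C)/C=C(C)/C=O | intermediate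
5 | bis(pinacolatoboryl)methane | CC1(C)OB(CB2OC(C)(C)C(C)(C)O2)OC1(C)C | starting material
6 | lithium bis(pinacolatoboryl)methanide | [Li+].[CH-](B1OC(C)(C)C(C)(C)O1)B1OC(C)(C)C(C)(C)O1 | intermediate
7 | 2-[(1E,3E,5S)-3,5-dimethylhepta-1,3-dien-1-yl]-4,4,5,5-tetramethyl-1,3,2-dioxaborolane | CC[C@H](C)/C=C(C)/C=C/B1OC(C)(C)C(C)(C)O1 | intermediate
8 | 6-chloro-4-methylpyridine-3-carboxylic acid | Cc1cc(Cl)ncc1C(=O)O | starting material
9 | 6-[(1E,3E,5S)-3,5-dimethylhepta-1,3-dien-1-yl]-4-methylpyridine-3-carboxylic acid | CC[C@H](C)/C=C(C)/C=C/c1cc(C)c(C(=O)O)cn1 | intermediate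
10 | (R)-lactic acid | C[C@@H](O)C(=O)O | starting material
11 | pivalaldehyde | CC(C)(C)C=O | starting material
12 | (2R,5R)-2-tert-butyl-5-methyl-1,3-dioxolan-4-one | C[C@H]1O[C@@H](C(C)(C)C)OC1=O | intermediate
13 | 6-[(1E,3E,5S)-3,5-dimethylhepta-1,3-dien-1-yl]-4-methylpyridine-3-carbonyl chloride | CC[C@H](C)/C=C(C)/C=C/c1cc(C)c(C(=O)Cl)cn1 | intermediate
14 | lithium (2R)-2-tert-butyl-5-methyl-1,3-dioxol-4-olate | CC1=C([O-])O[C@H](C(C)(C)C)O1.[Li+] | intermediate
15 | (2R,5S)-2-tert-butyl-5-{6-[(1E,3E,5S)-3,5-dimethylhepta-1,3-dien-1-yl]-4-methylpyridine-3-carbonyl}-5-methyl-1,3-dioxolan-4-one | C[C@@]1(C(=O)c2cnc(/C=C/C(C)=C/[C@@H](C)CC)cc2C)O[C@@H](C(C)(C)C)OC1=O | intermediate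
16 | lithium (7R)-3-[(1E,3E,5S)-3,5-dimethylhepta-1,3-dien-1-yl]-7-hydroxy-7-methyl-8-oxo-7,8-dihydroisoquinolin-6-olate | CC[C@H](C)/C=C(C)/C=C/c1cc2C=C([O-])[C@@](C)(O)C(=O)c2cn1.[Li+] | intermediate
17 | (7R)-3-[(1E,3E,5S)-3,5-dimethylhepta-1,3-dien-1-yl]-7-methyl-8-oxo-7,8-dihydroisoquinoline-6,7-diyl diacetate | CC[C@H](C)/C=C(C)/C=C/c1cc2C=C(OC(C)=O)[C@@](C)(OC(C)=O)C(=O)c2cn1 | intermediate
18 | 1,4-diiodobutane | ICCCCI | starting material
19 | butane-1,4-diyl bis(trifluoromethanesulfonate) | O=S(=O)(OCCCCOS(=O)(=O)C(F)(F)F)C(F)(F)F | intermediate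
20 | 2,2'-(butane-1,4-diyl)bis{(7R)-6,7-diacetoxy-3-[(1E,3E,5S)-3,5-dimethylhepta-1,3-dien-1-yl]-7-methyl-8-oxo-7,8-dihydroisoquinolin-2-ium} bis(trifluoromethanesulfonate) | CC[C@H](C)/C=C(C)/C=C/c1cc2C=C(OC(C)=O)[C@@](C)(OC(C)=O)C(=O)c2c[n+]1CCCC[n+]1cc2C(=O)[C@](C)(OC(C)=O)C(OC(C)=O)=Cc2cc1/C=C/C(C)=C/[C@@H](C)CC.[O-]S(=O)(=O)C(F)(F)F.[O-]S(=O)(=O)C(F)(F)F | intermediate
21 | 2,2'-(butane-1,4-diyl)bis{(7R)-7-acetoxy-3-[(1E,3E,5S)-3,5-dimethylhepta-1,3-dien-1-yl]-7-methylisoquinoline-6,8(2H,7H)-dione} | CC[C@H](C)/C=C(C)/C=C/C1=CC2=CC(=O)[C@@](C)(OC(C)=O)C(=O)C2=CN1CCCCN1C=C2C(=O)[C@](C)(OC(C)=O)C(=O)C=C2C=C1/C=C/C(C)=C/[C@@H](C)CC | intermediate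
22 | penazaphilone I, (7S,7'S,13S,13'S) | CC[C@H](C)/C=C(C)/C=C/C1=CC2=C(Cl)C(=O)[C@@](C)(OC(C)=O)C(=O)C2=CN1CCCCN1C=C2C(=O)[C@](C)(OC(C)=O)C(=O)C(Cl)=C2C=C1/C=C/C(C)=C/[C@@H](C)CC | target

Total step count: 7. Longest linear sequence: 6 steps (1, 2, 3, 5, 6, 7).

Steps most likely to fail

Step 5. Three processes could spoil it.
- The hindered enolate may be acylated on oxygen.
- Proton transfer from the 4-methyl group may outrun acylation. The picolyl anion would then open the dioxolanone first and stereocontrol at C7 would be lost.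
- The C5 enolate may capture the released pivalaldehyde.

The fallback sets out from 9, comes back at 15, and builds the C7–C8 bond by known aldol chemistry. Acid 9 is coupled with N,O-dimethylhydroxylamine (EDC, CH2Cl2) to the N-methoxy-N-methylamide F1. Reduction with iBu2AlH gives the pyridinecarbaldehyde F2. Aldol addition of enolate 14, again anti to the tert-butyl group, gives the carbinol F3 as both carbinol epimers. Dess–Martin oxidation gives 15, which is now isolated. LiN(SiMe3)2 and then Ac2O, as in step 5, lead on to 17.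

Step 6. The second quaternisation at the hindered, electron-poor nitrogen may be slow. The enol acetate may also be lost too early, which would open the way to O-alkylation. The fallback sets out from 17, comes back at 21, and alkylates an ambident anion instead of a neutral pyridine. Selective methanolysis of the enol acetate (NaHCO3, MeOH) gives the N–H vinylogous pyridone F4. Its caesium salt (Cs2CO3, DMF) is alkylated with half an equivalent of 18 to give 21.

Step 7. Chlorination may be incomplete at one of the two C5 sites, or site selectivity between C5 and the dienyl chains may be poor. The fallback sets out from 16, comes back at 22, and brings the chlorine in on the monomer.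
- The key step is quenched with aq. NH4Cl instead of Ac2O to give the ketol F5.
- NCS chlorinates its C5 enol carbon to the 5-chloro ketol F6.
- Ac2O with 4-(dimethylamino)pyridine gives the 5-chloro diacetate F7.
- Bis(triflate) 19 converts two equivalents of F7 into the bis(isoquinolinium) salt F8.
- Aqueous NaHCO3 cleaves F8 to 22.

Further compounds
F1 | step 5 | 6-[(1E,3E,5S)-3,5-dimethylhepta-1,3-dien-1-yl]-N-methoxy-N,4-dimethylpyridine-3-carboxamide | CC[C@H](C)/C=C(C)/C=C/c1cc(C)c(C(=O)N(C)OC)cn1
F2 | step 5 | 6-[(1E,3E,5S)-3,5-dimethylhepta-1,3-dien-1-yl]-4-methylpyridine-3-carbaldehyde | CC[C@H](C)/C=C(C)/C=C/c1cc(C)c(C=O)cn1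
F3 | step 5 | (2R,5S)-2-tert-butyl-5-({6-[(1E,3E,5S)-3,5-dimethylhepta-1,3-dien-1-yl]-4-methylpyridin-3-yl}hydroxymethyl)-5-methyl-1,3-dioxolan-4-one, both carbinol epimers | C[C@@]1(C(O)c2cnc(/C=C/C(C)=C/[C@@H](C)CC)cc2C)O[C@@H](C(C)(C)C)OC1=O
F4 | step 6 | (7R)-7-acetoxy-3-[(1E,3E,5S)-3,5-dimethylhepta-1,3-dien-1-yl]-7-methylisoquinoline-6,8(2H,7H)-dione | CC[C@H](C)/C=C(C)/C=C/C1=CC2=CC(=O)[C@@](C)(OC(C)=O)C(=O)C2=CN1
F5 | step 7 | (7R)-3-[(1E,3E,5S)-3,5-dimethylhepta-1,3-dien-1-yl]-6,7-dihydroxy-7-methylisoquinolin-8(7H)-one | CC[C@H](C)/C=C(C)/C=C/c1cc2C=C(O)[C@@](C)(O)C(=O)c2cn1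
F6 | step 7 | (7R)-5-chloro-3-[(1E,3E,5S)-3,5-dimethylhepta-1,3-dien-1-yl]-6,7-dihydroxy-7-methylisoquinolin-8(7H)-one | CC[C@H](C)/C=C(C)/C=C/c1cc2C(Cl)=C(O)[C@@](C)(O)C(=O)c2cn1
F7 | step 7 | (7R)-5-chloro-3-[(1E,3E,5S)-3,5-dimethylhepta-1,3-dien-1-yl]-7-methyl-8-oxo-7,8-dihydroisoquinoline-6,7-diyl diacetate | CC[C@H](C)/C=C(C)/C=C/c1cc2C(Cl)=C(OC(C)=O)[C@@](C)(OC(C)=O)C(=O)c2cn1
F8 | step 7 | 2,2'-(butane-1,4-diyl)bis{(7R)-6,7-diacetoxy-5-chloro-3-[(1E,3E,5S)-3,5-dimethylhepta-1,3-dien-1-yl]-7-methyl-8-oxo-7,8-dihydroisoquinolin-2-ium} bis(trifluoromethanesulfonate) | CC[C@H](C)/C=C(C)/C=C/c1cc2C(Cl)=C(OC(C)=O)[C@@](C)(OC(C)=O)C(=O)c2c[n+]1CCCC[n+]1cc2C(=O)[C@](C)(OC(C)=O)C(OC(C)=O)=C(Cl)c2cc1/C=C/C(C)=C/[C@@H](C)CC.[O-]S(=O)(=O)C(F)(F)F.[O-]S(=O)(=O)C(F)(F)F
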